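**Plan**

1. Retrosynthesis: remove the 4-methoxybenzoate (acylation of the C-8 hydroxyl) and the tertiary hydroxyl (hydration of a C-1=C-2 cyclopentene). Then cut C-1–isopropyl (enol triflate coupling) and C-5=C-6 (ring-closing metathesis). Then cut C-1–C-2 and C-3a–C-8a together, which opens a cyclopentanone to an acyclic allyl vinyl ether, itself cut at the enol C–O bond into two small chiral fragments.
2. Enabling feature: at the ketone level the five-membered ring is a 2,3,3-trisubstituted cyclopentanone – C-1 (carbonyl), C-8a (α-CH), quaternary C-3a (β) and the two unsubstituted CH2 groups C-3 and C-2. That is a 4-pentenal hydroacylation retron nested in a Claisen retron.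
3. Forward order: five-membered ring first (tandem Claisen rearrangement/hydroacylation), seven-membered ring second (metathesis), then enone, ester and, last, the tertiary alcohol.
4. Stereochemistry: C-8 from a Keck methallylation. C-3a/C-8a from the chair Claisen transition state ((E)-enol ether, (Z)-allyl unit), whose face is fixed by a dioxolane centre from (S)-glyceraldehyde acetonide that is later cut away. C-1 from hydration on the convex face.

Key step: step 10

Remark: ring atoms carry azulene locants (C-1 carbinol carbon, C-2 and C-3 CH2, C-3a quaternary carbon, C-4 ketone, C-5=C-6 alkene, C-7 CH2, C-8 ester carbon, C-8a ring-fusion CH). It is assumed that the [3,3] shift follows the usual allylic-strain model, with the new bond formed anti to the allylic C–O bond.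

**Route**

Step 1
Reactants: 1 (4S)-2,2-dimethyl-1,3-dioxolane-4-carbaldehyde
Product: 2 (4R)-4-ethynyl-2,2-dimethyl-1,3-dioxolane
Conditions: dimethyl (1-diazo-2-oxopropyl)phosphonate, K2CO3, MeOH, 0 °C to rt
Reagents that add atoms: dimethyl (1-diazo-2-oxopropyl)phosphonate, CC(=O)C(=[N+]=[N-])P(=O)(OC)OC
Why: Seyferth–Gilbert homologation in its Ohira–Bestmann form converts the aldehyde into the terminal alkyne under conditions mild enough that the α-alkoxy stereocentre should not epimerise (the descriptor changes from S to R only through the priority rules).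

Step 2
Reactants: 2 (4R)-4-ethynyl-2,2-dimethyl-1,3-dioxolane
Product: 3 methyl 3-[(4R)-2,2-dimethyl-1,3-dioxolan-4-yl]prop-2-ynoate
Conditions: n-BuLi, THF, −78 °C; then ClCO2Me
Reagents that add atoms: methyl chloroformate, COC(=O)Cl
Why: Deprotonation of the terminal alkyne and C-acylation of the lithium acetylide with a chloroformate is a standard route to ynoates.

Step 3
Reactants: 3 methyl 3-[(4R)-2,2-dimethyl-1,3-dioxolan-4-yl]prop-2-ynoate
Product: 4 methyl (2Z)-3-[(4R)-2,2-dimethyl-1,3-dioxolan-4-yl]but-2-enoate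
Conditions: Me2CuLi (from MeLi and CuI), THF, −78 °C; MeOH quench at −78 °C
Reagents that add atoms: lithium dimethylcuprate, [Li+].C[Cu-]C
Why: Conjugate syn-carbocupration of the ynoate by the Gilman reagent with low-temperature protonation places the new methyl group and the vinylic hydrogen cis, which should give the (Z)-enoate with the dioxolane cis to the ester.

Step 4
Reactants: 4 methyl (2Z)-3-[(4R)-2,2-dimethyl-1,3-dioxolan-4-yl]but-2-enoate
Product: 5 (2Z)-3-[(4R)-2,2-dimethyl-1,3-dioxolan-4-yl]but-2-en-1-ol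
Conditions: diisobutylaluminium hydride, CH2Cl2, −78 °C
Reagents that add atoms: none
Why: 1,2-Reduction of the enoate with diisobutylaluminium hydride should give the allylic alcohol with the (Z)-geometry untouched.

Step 5
Reactants: 6 3-(trimethylsilyl)prop-2-ynal
Product: 7 (3S)-5-methyl-1-(trimethylsilyl)hex-5-en-1-yn-3-ol
Conditions: (S)-BINOL (10 mol %), Ti(OiPr)4 (10 mol %), 4 Å MS, tributyl(2-methylallyl)stannane, CH2Cl2, −20 °C
Reagents that add atoms: tributyl(2-methylprop-2-en-1-yl)stannane, CCCC[Sn](CCCC)(CCCC)CC(C)=C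
Why: Keck asymmetric allylation (BINOL–titanium-catalysed addition of the methallylstannane to the ynal) should set the future C-8 carbinol centre as S with the (S)-ligand.

Step 6
Reactants: 7 (3S)-5-methyl-1-(trimethylsilyl)hex-5-en-1-yn-3-ol
Product: 8 (3S)-5-methylhex-5-en-1-yn-3-ol
Conditions: K2CO3 (cat.), MeOH, rt
Reagents that add atoms: none
Why: Base-catalysed methanolysis cleaves the alkynyl C–Si bond (protiodesilylation) without touching the carbinol centre.

Step 7
Reactants: 8 (3S)-5-methylhex-5-en-1-yn-3-ol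
Product: 9 tert-butyl(dimethyl){[(3S)-5-methylhex-5-en-1-yn-3-yl]oxy}silane
Conditions: TBSCl, imidazole, DMF, rt
Reagents that add atoms: tert-butyl(chloro)dimethylsilane, CC(C)(C)[Si](C)(C)Cl
Why: Imidazole-promoted silylation protects the future C-8 oxygen through the basic, thermal and organometallic steps that follow.

Step 8
Reactants: 9 tert-butyl(dimethyl){[(3S)-5-methylhex-5-en-1-yn-3-yl]oxy}silane
Product: 10 tert-butyl{[(1E,3S)-1-iodo-5-methylhexa-1,5-dien-3-yl]oxy}dimethylsilane
Conditions: Cp2Zr(H)Cl, THF, rt; then I2, 0 °C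
Reagents that add atoms: iodine, II
Why: Hydrozirconation adds Zr–H syn across the terminal alkyne with zirconium on the terminal carbon and iodinolysis proceeds with retention, which should give the (E)-iodoalkene while the 1,1-disubstituted alkene reacts much more slowly.

Step 9
Reactants: 5 (2Z)-3-[(4R)-2,2-dimethyl-1,3-dioxolan-4-yl]but-2-en-1-ol; 10 tert-butyl{[(1E,3S)-1-iodo-5-methylhexa-1,5-dien-3-yl]oxy}dimethylsilane
Product: 11 tert-butyl{[(1E,3S)-1-{[(2Z)-3-[(4R)-2,2-dimethyl-1,3-dioxolan-4-yl]but-2-en-1-yl]oxy}-5-methylhexa-1,5-dien-3-yl]oxy}dimethylsilane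
Conditions: CuI (10 mol %), 3,4,7,8-tetramethyl-1,10-phenanthroline (20 mol %), Cs2CO3, toluene, 80 °C
Reagents that add atoms: none
Why: The CuI/phenanthroline-catalysed Ullmann-type C–O coupling of a vinyl iodide with an alcohol proceeds with retention of alkene geometry and should give the (E)-enol (Z)-allyl ether below the temperature at which it rearranges.

Step 10
Reactants: 11 tert-butyl{[(1E,3S)-1-{[(2Z)-3-[(4R)-2,2-dimethyl-1,3-dioxolan-4-yl]but-2-en-1-yl]oxy}-5-methylhexa-1,5-dien-3-yl]oxy}dimethylsilane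
Product: 13 (2R,3S)-2-[(1S)-1-{[tert-butyl(dimethyl)silyl]oxy}-3-methylbut-3-en-1-yl]-3-[(4R)-2,2-dimethyl-1,3-dioxolan-4-yl]-3-methylcyclopentan-1-one, via Claisen aldehyde 12 (not isolated)
Conditions: [Rh(cod)Cl]2 (5 mol %), dppe (10 mol %), PhCN, 130 °C, sealed tube
Reagents that add atoms: none
Why: Heating triggers a Claisen [3,3]-sigmatropic shift of the allyl vinyl ether that forges C-3a–C-8a and unveils the 4-pentenal 12; the rhodium catalyst then inserts into the aldehyde C–H bond, the acylrhodium hydride adds across the new vinyl group and reductive elimination forges C-1–C-2, the closest known reaction type being the rhodium-catalysed tandem Claisen rearrangement/intramolecular hydroacylation of allyl vinyl ethers to cyclopentanones. The five-membered ring is the only ring closed here and it closes through a six-membered acylrhodacycle (anti-Markovnikov hydrometalation, formally a 5-endo hydroacylation that needs the metal). C-3a and C-8a come from the chair transition state in which the C-8 side chain of the (E)-enol ether is equatorial and the dioxolane of the (Z)-allyl unit axial, which puts the methyl group and H-8a cis; the absolute sense comes from the dioxolane stereocentre, whose C–H eclipses the alkene because of 1,3-allylic strain so that the new bond forms anti to its C–O bond. The step needs facial selectivity in the [3,3] shift, secured by that locked conformer (the C-8 centre on the (E)-enol ether should exert little bias), and chemoselective hydroacylation, secured because only the vinyl group can form a five-membered ring with the aldehyde and, sitting on a quaternary carbon, cannot isomerise.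

Step 11
Reactants: 13 (2R,3S)-2-[(1S)-1-{[tert-butyl(dimethyl)silyl]oxy}-3-methylbut-3-en-1-yl]-3-[(4R)-2,2-dimethyl-1,3-dioxolan-4-yl]-3-methylcyclopentan-1-one
Product: 14 (4S,5R)-5-[(1S)-1-{[tert-butyl(dimethyl)silyl]oxy}-3-methylbut-3-en-1-yl]-4-[(4R)-2,2-dimethyl-1,3-dioxolan-4-yl]-4-methylcyclopent-1-en-1-yl trifluoromethanesulfonate
Conditions: KN(SiMe3)2, THF, −78 °C; then PhNTf2
Reagents that add atoms: N-phenylbis(trifluoromethanesulfonimide), O=S(=O)(N(c1ccccc1)S(=O)(=O)C(F)(F)F)C(F)(F)F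
Why: Kinetic deprotonation with the bulky amide base should occur at the unhindered CH2 (C-2) and not at the tertiary C-8a, and O-sulfonylation of the enolate gives the less substituted enol triflate, which also locks C-8a against epimerisation.

Step 12
Reactants: 14 (4S,5R)-5-[(1S)-1-{[tert-butyl(dimethyl)silyl]oxy}-3-methylbut-3-en-1-yl]-4-[(4R)-2,2-dimethyl-1,3-dioxolan-4-yl]-4-methylcyclopent-1-en-1-yl trifluoromethanesulfonate
Product: 15 tert-butyl({(1S)-1-[(1R,5S)-5-[(4R)-2,2-dimethyl-1,3-dioxolan-4-yl]-5-methyl-2-(propan-2-yl)cyclopent-2-en-1-yl]-3-methylbut-3-en-1-yl}oxy)dimethylsilane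
Conditions: iPrZnBr, Pd(OAc)2 (2 mol %), CPhos (4 mol %), THF–toluene, rt
Reagents that add atoms: isopropylzinc bromide, CC(C)[Zn]Br
Why: Negishi coupling of the alkenyl triflate with the secondary alkylzinc reagent, with CPhos to outrun β-hydride elimination and chain-walking, should install the isopropyl group on C-1.

Step 13
Reactants: 15 tert-butyl({(1S)-1-[(1R,5S)-5-[(4R)-2,2-dimethyl-1,3-dioxolan-4-yl]-5-methyl-2-(propan-2-yl)cyclopent-2-en-1-yl]-3-methylbut-3-en-1-yl}oxy)dimethylsilane
Product: 16 (1S,2R)-2-[(1S)-1-{[tert-butyl(dimethyl)silyl]oxy}-3-methylbut-3-en-1-yl]-1-methyl-3-(propan-2-yl)cyclopent-3-ene-1-carbaldehyde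
Conditions: H5IO6, EtOAc, rt
Reagents that add atoms: none
Why: Periodic acid hydrolyses the terminal acetonide and cleaves the released 1,2-diol in one pot (glycol cleavage), unmasking the neopentyl aldehyde (future C-4), which cannot epimerise.

Step 14
Reactants: 16 (1S,2R)-2-[(1S)-1-{[tert-butyl(dimethyl)silyl]oxy}-3-methylbut-3-en-1-yl]-1-methyl-3-(propan-2-yl)cyclopent-3-ene-1-carbaldehyde
Product: 17 1-[(1S,2R)-2-[(1S)-1-{[tert-butyl(dimethyl)silyl]oxy}-3-methylbut-3-en-1-yl]-1-methyl-3-(propan-2-yl)cyclopent-3-en-1-yl]prop-2-en-1-ol (both carbinol epimers)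
Conditions: vinylmagnesium bromide, THF, −78 to 0 °C
Reagents that add atoms: vinylmagnesium bromide, C=C[Mg]Br
Why: Grignard addition to the aldehyde supplies C-5 as a vinyl group, and the new carbinol centre need not be controlled because it is oxidised in step 16.

Step 15
Reactants: 17 1-[(1S,2R)-2-[(1S)-1-{[tert-butyl(dimethyl)silyl]oxy}-3-methylbut-3-en-1-yl]-1-methyl-3-(propan-2-yl)cyclopent-3-en-1-yl]prop-2-en-1-ol
Product: 18 (3aS,8S,8aR)-8-{[tert-butyl(dimethyl)silyl]oxy}-3a,6-dimethyl-1-(propan-2-yl)-3,3a,4,7,8,8a-hexahydroazulen-4-ol (both C-4 epimers)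
Conditions: second-generation Grubbs catalyst (5 mol %), CH2Cl2 (0.005 M), 40 °C
Reagents that add atoms: none
Why: Ring-closing metathesis between the vinyl carbinol and the 2-methylallyl group should close the seven-membered ring as the trisubstituted C-5=C-6 alkene, which is possible because the two arms are cis on the cyclopentene.

Step 16
Reactants: 18 (3aS,8S,8aR)-8-{[tert-butyl(dimethyl)silyl]oxy}-3a,6-dimethyl-1-(propan-2-yl)-3,3a,4,7,8,8a-hexahydroazulen-4-ol
Product: 19 (3aS,8S,8aR)-8-{[tert-butyl(dimethyl)silyl]oxy}-3a,6-dimethyl-1-(propan-2-yl)-3a,7,8,8a-tetrahydroazulen-4(3H)-one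
Conditions: Dess–Martin periodinane, CH2Cl2, rt
Reagents that add atoms: none
Why: Dess–Martin oxidation of the allylic alcohol should give the conjugated enone and removes the uncontrolled C-4 centre.

Step 17
Reactants: 19 (3aS,8S,8aR)-8-{[tert-butyl(dimethyl)silyl]oxy}-3a,6-dimethyl-1-(propan-2-yl)-3a,7,8,8a-tetrahydroazulen-4(3H)-one
Product: 20 (3aS,8S,8aR)-8-hydroxy-3a,6-dimethyl-1-(propan-2-yl)-3a,7,8,8a-tetrahydroazulen-4(3H)-one
Conditions: Bu4NF, AcOH, THF, 0 °C to rt
Reagents that add atoms: none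
Why: Fluoride cleaves the silyl ether, and buffering with acetic acid should prevent base-induced elimination across C-7/C-8.

Step 18
Reactants: 20 (3aS,8S,8aR)-8-hydroxy-3a,6-dimethyl-1-(propan-2-yl)-3a,7,8,8a-tetrahydroazulen-4(3H)-one
Product: 21 (3aS,8S,8aR)-3a,6-dimethyl-4-oxo-1-(propan-2-yl)-3,3a,4,7,8,8a-hexahydroazulen-8-yl 4-methoxybenzoate
Conditions: 4-methoxybenzoyl chloride, Et3N, DMAP (cat.), CH2Cl2, 0 °C to rt
Reagents that add atoms: 4-methoxybenzoyl chloride, COc1ccc(cc1)C(Cl)=O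
Why: DMAP-catalysed acylation of the only hydroxyl group installs the 4-methoxybenzoate with retention at C-8.

Step 19
Reactants: 21 (3aS,8S,8aR)-3a,6-dimethyl-4-oxo-1-(propan-2-yl)-3,3a,4,7,8,8a-hexahydroazulen-8-yl 4-methoxybenzoate
Product: 22 (1R,3aS,8S,8aR)-1-hydroxy-3a,6-dimethyl-4-oxo-1-(propan-2-yl)-1,2,3,3a,4,7,8,8a-octahydroazulen-8-yl 4-methoxybenzoate
Conditions: Co(acac)2 (20 mol %), PhSiH3, O2 (1 atm), iPrOH–THF, rt
Reagents that add atoms: dioxygen, O=O
Why: Mukaiyama hydration (cobalt-hydride hydrogen-atom transfer to C-2, capture of the tertiary C-1 radical by O2) should give the Markovnikov alcohol with oxygen delivered on the convex face anti to the C-8 substituent, so that the hydroxyl is cis to H-8a and the angular methyl group, while the β,β-disubstituted enone should react far more slowly.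

**Compound list**

1 | (4S)-2,2-dimethyl-1,3-dioxolane-4-carbaldehyde ((S)-glyceraldehyde acetonide) | O=C[C@@H]1COC(C)(C)O1 | starting material
2 | (4R)-4-ethynyl-2,2-dimethyl-1,3-dioxolane | C#C[C@@H]1COC(C)(C)O1 | intermediate
3 | methyl 3-[(4R)-2,2-dimethyl-1,3-dioxolan-4-yl]prop-2-ynoate | COC(=O)C#C[C@@H]1COC(C)(C)O1 | intermediate
4 | methyl (2Z)-3-[(4R)-2,2-dimethyl-1,3-dioxolan-4-yl]but-2-enoate | COC(=O)/C=C(/C)[C@@H]1COC(C)(C)O1 | intermediate
5 | (2Z)-3-[(4R)-2,2-dimethyl-1,3-dioxolan-4-yl]but-2-en-1-ol | OC/C=C(/C)[C@@H]1COC(C)(C)O1 | intermediate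
6 | 3-(trimethylsilyl)prop-2-ynal | C[Si](C)(C)C#CC=O | starting material
7 | (3S)-5-methyl-1-(trimethylsilyl)hex-5-en-1-yn-3-ol | C[Si](C)(C)C#C[C@@H](O)CC(C)=C | intermediate
8 | (3S)-5-methylhex-5-en-1-yn-3-ol | C#C[C@@H](O)CC(C)=C | intermediate
9 | tert-butyl(dimethyl){[(3S)-5-methylhex-5-en-1-yn-3-yl]oxy}silane | C#C[C@@H](O[Si](C)(C)C(C)(C)C)CC(C)=C | intermediate
10 | tert-butyl{[(1E,3S)-1-iodo-5-methylhexa-1,5-dien-3-yl]oxy}dimethylsilane | I/C=C/[C@@H](O[Si](C)(C)C(C)(C)C)CC(C)=C | intermediate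
11 | tert-butyl{[(1E,3S)-1-{[(2Z)-3-[(4R)-2,2-dimethyl-1,3-dioxolan-4-yl]but-2-en-1-yl]oxy}-5-methylhexa-1,5-dien-3-yl]oxy}dimethylsilane | CC1(C)OC[C@H](O1)/C(C)=C\CO/C=C/[C@@H](O[Si](C)(C)C(C)(C)C)CC(C)=C | intermediate
12 | (2R,3S)-2-[(1S)-1-{[tert-butyl(dimethyl)silyl]oxy}-3-methylbut-3-en-1-yl]-3-[(4R)-2,2-dimethyl-1,3-dioxolan-4-yl]-3-methylpent-4-enal (Claisen aldehyde, not isolated) | CC1(C)OC[C@H](O1)[C@@](C)(C=C)[C@@H](C=O)[C@@H](O[Si](C)(C)C(C)(C)C)CC(C)=C | intermediate
13 | (2R,3S)-2-[(1S)-1-{[tert-butyl(dimethyl)silyl]oxy}-3-methylbut-3-en-1-yl]-3-[(4R)-2,2-dimethyl-1,3-dioxolan-4-yl]-3-methylcyclopentan-1-one | CC1(C)OC[C@H](O1)[C@@]2(C)CCC(=O)[C@H]2[C@@H](O[Si](C)(C)C(C)(C)C)CC(C)=C | intermediate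
14 | (4S,5R)-5-[(1S)-1-{[tert-butyl(dimethyl)silyl]oxy}-3-methylbut-3-en-1-yl]-4-[(4R)-2,2-dimethyl-1,3-dioxolan-4-yl]-4-methylcyclopent-1-en-1-yl trifluoromethanesulfonate | CC1(C)OC[C@H](O1)[C@@]2(C)CC=C(OS(=O)(=O)C(F)(F)F)[C@H]2[C@@H](O[Si](C)(C)C(C)(C)C)CC(C)=C | intermediate
15 | tert-butyl({(1S)-1-[(1R,5S)-5-[(4R)-2,2-dimethyl-1,3-dioxolan-4-yl]-5-methyl-2-(propan-2-yl)cyclopent-2-en-1-yl]-3-methylbut-3-en-1-yl}oxy)dimethylsilane | CC1(C)OC[C@H](O1)[C@@]2(C)CC=C(C(C)C)[C@H]2[C@@H](O[Si](C)(C)C(C)(C)C)CC(C)=C | intermediate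
16 | (1S,2R)-2-[(1S)-1-{[tert-butyl(dimethyl)silyl]oxy}-3-methylbut-3-en-1-yl]-1-methyl-3-(propan-2-yl)cyclopent-3-ene-1-carbaldehyde | O=C[C@@]1(C)CC=C(C(C)C)[C@H]1[C@@H](O[Si](C)(C)C(C)(C)C)CC(C)=C | intermediate
17 | 1-[(1S,2R)-2-[(1S)-1-{[tert-butyl(dimethyl)silyl]oxy}-3-methylbut-3-en-1-yl]-1-methyl-3-(propan-2-yl)cyclopent-3-en-1-yl]prop-2-en-1-ol (both carbinol epimers) | C=CC(O)[C@@]1(C)CC=C(C(C)C)[C@H]1[C@@H](O[Si](C)(C)C(C)(C)C)CC(C)=C | intermediate
18 | (3aS,8S,8aR)-8-{[tert-butyl(dimethyl)silyl]oxy}-3a,6-dimethyl-1-(propan-2-yl)-3,3a,4,7,8,8a-hexahydroazulen-4-ol (both C-4 epimers) | CC(C)(C)[Si](C)(C)O[C@H]1CC(C)=CC(O)[C@@]2(C)CC=C(C(C)C)[C@@H]12 | intermediate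
19 | (3aS,8S,8aR)-8-{[tert-butyl(dimethyl)silyl]oxy}-3a,6-dimethyl-1-(propan-2-yl)-3a,7,8,8a-tetrahydroazulen-4(3H)-one | CC(C)(C)[Si](C)(C)O[C@H]1CC(C)=CC(=O)[C@@]2(C)CC=C(C(C)C)[C@@H]12 | intermediate
20 | (3aS,8S,8aR)-8-hydroxy-3a,6-dimethyl-1-(propan-2-yl)-3a,7,8,8a-tetrahydroazulen-4(3H)-one | O[C@H]1CC(C)=CC(=O)[C@@]2(C)CC=C(C(C)C)[C@@H]12 | intermediate
21 | (3aS,8S,8aR)-3a,6-dimethyl-4-oxo-1-(propan-2-yl)-3,3a,4,7,8,8a-hexahydroazulen-8-yl 4-methoxybenzoate | COc1ccc(cc1)C(=O)O[C@H]2CC(C)=CC(=O)[C@@]3(C)CC=C(C(C)C)[C@@H]23 | intermediate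
22 | (1R,3aS,8S,8aR)-1-hydroxy-3a,6-dimethyl-4-oxo-1-(propan-2-yl)-1,2,3,3a,4,7,8,8a-octahydroazulen-8-yl 4-methoxybenzoate | COc1ccc(C(=O)O[C@H]2CC(C)=CC(=O)[C@@]3(C)CC[C@@](O)(C(C)C)[C@@H]23)cc1 | target

**Totals**

Total step count: 19. Longest linear sequence: 15 steps (steps 1–4 or 5–8, then 9–19).

**Steps most likely to fail**

Step 10. The acylrhodium hydride may lose CO at the temperature the sigmatropic shift needs, the 2-methylallyl group may isomerise, the [3,3] shift may not be fully face-selective, and the centre α to the aldehyde may epimerise before ring closure. The fallback sets out from 11 and comes back at 15. Compound 11 would be rearranged alone (toluene, 120 °C) and the aldehyde 12 isolated. Addition of iPrMgCl (THF, −78 °C) would give the isopropyl carbinol F1. Hydroboration of the vinyl group with disiamylborane and oxidative work-up (NaOH, H2O2) would give the diol F2, the 1,1-disubstituted alkene reacting much more slowly. Swern oxidation would give the keto aldehyde F3. An intramolecular McMurry coupling (TiCl3, Zn–Cu couple, DME, reflux) would then join the two carbonyl carbons and return to the route at the cyclopentene 15, making steps 10 to 12 unnecessary.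

Step 19. Hydrogen-atom transfer may also reach the enone (conjugate reduction or α-oxidation), and oxygen capture may not be fully face-selective. The fallback sets out from 19 and comes back at 22; it starts before the ester is on because a hydride reagent is used. Epoxidation of 19 with mCPBA (NaHCO3, CH2Cl2, 0 °C; the enone is inert) should give the convex-face epoxide F4. LiAlH4 (THF) would open it at the secondary carbon C-2 and reduce the ketone, giving the diol F5. MnO2 would re-oxidise only the allylic alcohol to the hydroxy enone F6. Bu4NF would give the diol F7, and acylation of its secondary hydroxyl with 4-methoxybenzoyl chloride (Et3N, DMAP) would give 22.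

Step 15. Metathesis to a trisubstituted cycloheptene beside a quaternary carbon may be slow, so that dimerisation or catalyst decay competes. The fallback sets out from 16 and comes back at 19. A Me2AlCl-promoted intramolecular carbonyl-ene cyclisation of aldehyde 16 (CH2Cl2, −78 to 0 °C) would close the seven-membered ring by attack of the 2-methylallyl terminus on the aldehyde, giving the methylenecycloheptanol F8 (its endocyclic alkene isomer converges later). Dess–Martin oxidation would give the β,γ-unsaturated ketone F9, and DBU would move the double bond into conjugation to give 19, making steps 14 to 16 unnecessary.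

**Further compounds**

F1 | step 10 | isopropyl carbinol from aldehyde 12 (CHO converted into CH(OH)CH(CH3)2, both carbinol epimers, other centres as in 12) | CC1(C)OC[C@H](O1)[C@@](C)(C=C)[C@@H](C(O)C(C)C)[C@@H](O[Si](C)(C)C(C)(C)C)CC(C)=C
F2 | step 10 | diol from F1 (vinyl group converted into CH2CH2OH) | CC1(C)OC[C@H](O1)[C@@](C)(CCO)[C@@H](C(O)C(C)C)[C@@H](O[Si](C)(C)C(C)(C)C)CC(C)=C
F3 | step 10 | keto aldehyde from F2 (isopropyl ketone and CH2CHO arm on adjacent carbons) | CC1(C)OC[C@H](O1)[C@@](C)(CC=O)[C@@H](C(=O)C(C)C)[C@@H](O[Si](C)(C)C(C)(C)C)CC(C)=C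
F4 | step 19 | C-1/C-2 epoxide of 19, oxygen on the face of H-8a and the angular methyl group | CC(C)(C)[Si](C)(C)O[C@H]1CC(C)=CC(=O)[C@@]2(C)C[C@@H]3O[C@]3(C(C)C)[C@@H]12
F5 | step 19 | (1R,3aS,8S,8aR)-8-{[tert-butyl(dimethyl)silyl]oxy}-3a,6-dimethyl-1-(propan-2-yl)-1,2,3,3a,4,7,8,8a-octahydroazulene-1,4-diol (both C-4 epimers) | CC(C)(C)[Si](C)(C)O[C@H]1CC(C)=CC(O)[C@@]2(C)CC[C@@](O)(C(C)C)[C@@H]12
F6 | step 19 | (1R,3aS,8S,8aR)-8-{[tert-butyl(dimethyl)silyl]oxy}-1-hydroxy-3a,6-dimethyl-1-(propan-2-yl)-2,3,3a,7,8,8a-hexahydroazulen-4(1H)-one | CC(C)(C)[Si](C)(C)O[C@H]1CC(C)=CC(=O)[C@@]2(C)CC[C@@](O)(C(C)C)[C@@H]12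
F7 | step 19 | (1R,3aS,8S,8aR)-1,8-dihydroxy-3a,6-dimethyl-1-(propan-2-yl)-2,3,3a,7,8,8a-hexahydroazulen-4(1H)-one | O[C@H]1CC(C)=CC(=O)[C@@]2(C)CC[C@@](O)(C(C)C)[C@@H]12
F8 | step 15 | (3aS,8S,8aR)-8-{[tert-butyl(dimethyl)silyl]oxy}-3a-methyl-6-methylidene-1-(propan-2-yl)-3,3a,4,5,6,7,8,8a-octahydroazulen-4-ol (both C-4 epimers) | CC(C)(C)[Si](C)(C)O[C@H]1CC(=C)CC(O)[C@@]2(C)CC=C(C(C)C)[C@@H]12
F9 | step 15 | (3aS,8S,8aR)-8-{[tert-butyl(dimethyl)silyl]oxy}-3a-methyl-6-methylidene-1-(propan-2-yl)-3a,5,6,7,8,8a-hexahydroazulen-4(3H)-one | CC(C)(C)[Si](C)(C)O[C@H]1CC(=C)CC(=O)[C@@]2(C)CC=C(C(C)C)[C@@H]12
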